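The runs come from a simulation for an exercise, and the scatter is random.

The pitfall is to treat a percentage from the south-west run as a yield that carries over to another charge, when a percentage is a concentration divided by the charge.

* the flasks put in order of amount of target, in percent of the solid substrate charged, best first, at 15 min (grey / red / amber / green / teal)
* the amount of target, in percent of the solid substrate charged of the flask you put first, at 15 min
* the amount of target, in percent of the solid substrate charged of the flask you put last, at 15 min

| setting | south-west | grey | red | amber | green | teal |
|---|---|---|---|---|---|---|
| solid substrate | 0.042 M | 0.080 M | 0.12 M | 0.25 M | 0.060 M | 0.15 M |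
| remark | run made earlier |  |  |  |  |  |
| time |  | 15 min | 15 min | 15 min | 15 min | 15 min |

- south-west (time / min: target / %, solid substrate / %): 2.00: 1.5, 85.8; 4.00: 5.9, 71.5; 6.00: 12.3, 58.9; 8.00: 19.4, 45.7; 10.0: 25.6, 33.8

(scatter of a reading: 0.5 percentage points)

- at the start none of the solid substrate is in solution
- in a conversion other conformer counts as not yet reacted; third conformer counts as reacted
- what has only dissolved of solid substrate counts as not reacted
- a reading or a percentage of target counts all its forms, free or not

In the south-west run the solid substrate falls steadily from 85.8% at 2.00 min to 33.8% at 10.0 min, which is 0.00273 M min⁻¹. The loss between readings eases from 14 percentage points to 12 points as the solid shrinks, close to apparent zero order, so this reckoning takes the same rate for each charge. The times then form a ladder. On the lowest rung stands the lag of target in the south-west run, 2.30 min, read by running the last readings back to zero, and it is shorter than the asked time. After the lag, dividing the rise of target by the fall of solid, so that time drops out, gives a reading of s = 0.530 of target per solid lost. On the top rung stands the life of the solid, charge divided by rate. Of the asked flasks, green has the smallest charge, and even there the reckoned life of 22.0 min is longer than 15 min; amber's is 91.6 min.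

Each flask should therefore hold the same concentration of target at 15 min. This output, C, is what the south-west run held at 10.0 min plus s times the solid lost afterwards: 0.0180 M. Dividing C by the charge gives 30.0% for green and 7.19% for amber, which has the largest charge of the asked flasks.

The forecast gives green > grey > red > teal > amber, with 30% (25% to 40%) for green and 7.3% (5.5% to 11%) for amber, because “the smallest charge ranks best”; its amber figure stands above this reckoning's.

The flasks give green > grey > red > teal > amber, from 32.6% in green to 7.82% in amber, and the mechanism behind them is this:

    solid substrate ⇌ starting material, rate k1*(cs1 - [starting material]) while solid is left; crystals form when [starting material] > cs1 (solubility = 0.0850 M, k = 0.0363 min⁻¹)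
    starting material → target (k = 0.134 min⁻¹)
    third conformer → third product (k = 3.74 min⁻¹)
    crystals ⇌ target, rate k4*(cs4 - [target]) while solid is left; crystals form when [target] > cs4 (solubility = 0.220 M, k = 4.19 min⁻¹)
    other conformer ⇌ third conformer (K = 2.60, k = 0.164 min⁻¹)
    other conformer → isomer of the product (k = 0.335 min⁻¹)
    starting material ⇌ other conformer (K = 1.10, k = 0.0387 min⁻¹)
    starting material ⇌ dormant form (K = 0.953, k = 0.0228 min⁻¹)

In concentration, green holds 0.0195 M of target and amber 0.0195 M, nearly the same and more than C. On teal, C gives 12.0% against a simulated 13.0%. Left to 150 min, with solid substrate at 0% in green and 0% in amber, green holds 78.1% of target and amber 77.1%.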